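## Retrosynthetic overview
1. Target oleate ⇒ (S)-α-cyclogeranylgeranyl acetate + methyl oleate. This is an acyl swap at the C1 oxygen, and the Z-alkene is bought in.
2. (S)-α-cyclogeranylgeranyl acetate ⇒ all-E-geranylgeranyl acetate by disconnecting C10–C15. Forward, this is a metal-free cyclisation catalysed by a chiral Brønsted acid and interrupted after one ring. It sets C10 (S) and places the 11,12-alkene.
3. Geranylgeranyl acetate ⇒ geranylgeraniol + acetic anhydride.
4. Ring order: ring A is the only ring and forms in step 2. The 2E and 6E alkenes come unchanged from geranylgeraniol.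

Atom numbers follow geranylgeraniol (C1 = CH2O, C15 = terminal CMe2 carbon).

Catalyst IDPi-T is a new member of the imidodiphosphorimidate (IDPi) Brønsted acid family. Two (S)-3,3′-di(triphenylen-2-yl)-1,1′-bi-2-naphthol phosphorus units are bridged by one nitrogen, each phosphorus carries an N-SO2C6F5 imido group, and there is one acidic N–H.

Assumption: the (S,S) form of IDPi-T is taken to give the S product. If the first run shows the opposite sense, the (R,R) form is used and nothing else changes.

## Route

**Step 1**
Reactants: 1 all-E-geranylgeraniol; 2 acetic anhydride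
Product: 3 (2E,6E,10E)-geranylgeranyl acetate
Conditions: Ac2O (1.5 equiv), Et3N, DMAP (5 mol %), CH2Cl2, 0 °C to rt
Reagents that add atoms: acetic anhydride (compound 2), CC(=O)OC(C)=O
Why: DMAP-catalysed O-acylation of a primary allylic alcohol under basic conditions causes no allylic transposition or E/Z erosion and creates no stereocenter, and the small acetate switches off the 2,3-alkene for step 2, keeps the oleate Z-alkene away from strong acid, and leaves the key product assayable by chiral GC or HPLC and purifiable on AgNO3/SiO2.

**Step 2**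
Reactants: 3 (2E,6E,10E)-geranylgeranyl acetate
Product: 5 (S)-α-cyclogeranylgeranyl acetate [(2E,6E)-3,7-dimethyl-9-[(1S)-2,6,6-trimethylcyclohex-2-en-1-yl]nona-2,6-dien-1-yl acetate], via monocyclic tertiary cation 4 (not isolated)
Conditions: (S,S)-IDPi-T (5 mol %), dry methylcyclohexane/PhCF3 4:1 (0.02 M), 0 °C, run to ca. 80 % conversion; Et3N quench; AgNO3/SiO2 chromatography (recovered 3 is recycled)
Reagents that add atoms: none
Why: Proposed new method: an interrupted, enantioselective protonative polyene cyclisation in which the confined acid protonates only the sterically open terminal isopropylidene at C14. C15 then closes onto the Re face of C10 of the E-10,11-alkene through a chair-folded terminal isoprene pair held between the triphenylenyl walls, which sets C10 as S. In a non-polar medium that donates no hydrogen bonds, the contact ion pair 4 should collapse by proton transfer faster than a second ring can close, because the anion has just delivered its proton at C14, sits over the C12–C14 edge of the new ring, and can take a C12 hydrogen to give the α-olefin. The competing closure is slow because the C1–C9 tail stays outside the pocket, carries no terminating nucleophile, and must fold before its 6,7-alkene can reach C11. The hindered C10–H is not removed, and the product alkenes are too encumbered to re-enter the pocket. The closest known reaction types are the IDPi-catalysed protonative polyene cyclisation of homofarnesol to ambroxide in fluorinated alcohols (a full cascade) and the partial, ring A only cyclisations seen with stoichiometric chiral Lewis-acid-assisted Brønsted acids; neither has been made catalytic, metal-free, ring A only and α-olefin-selective on a polyprenyl ester.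

**Step 3**
Reactants: 5 (S)-α-cyclogeranylgeranyl acetate; 6 methyl oleate
Product: 8 (2E,6E)-3,7-dimethyl-9-[(1S)-2,6,6-trimethylcyclohex-2-en-1-yl]nona-2,6-dien-1-yl (9Z)-octadec-9-enoate (target), via sodium alkoxide 7 (not isolated)
Conditions: 6 (3 equiv), NaOMe (10 mol %, solid), neat, 60 °C, 20 mbar; SiO2 chromatography
Reagents that add atoms: methyl oleate (compound 6), CCCCCCCC/C=C\CCCCCCCC(=O)OC
Why: Alkoxide-catalysed ester interchange (transesterification) is pulled to completion by stripping off the volatile acetate ester, as practised for retinyl acetate to retinyl palmitate, and the base touches neither C10 (no acidic hydrogen) nor the E,E and Z alkenes.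

## Compound list
1 | all-E-geranylgeraniol, (2E,6E,10E)-3,7,11,15-tetramethylhexadeca-2,6,10,14-tetraen-1-ol | OC/C=C(\C)CC/C=C(\C)CC/C=C(\C)CCC=C(C)C | starting material
2 | acetic anhydride | CC(=O)OC(C)=O | starting material
3 | (2E,6E,10E)-geranylgeranyl acetate | CC(=O)OC/C=C(\C)CC/C=C(\C)CC/C=C(\C)CCC=C(C)C | intermediate
4 | (2R)-2-[(3E,7E)-9-acetoxy-3,7-dimethylnona-3,7-dien-1-yl]-1,3,3-trimethylcyclohexyl cation, ion pair with the IDPi-T anion | CC(=O)OC/C=C(\C)CC/C=C(\C)CC[C@@H]1[C+](C)CCCC1(C)C | intermediate (not isolated)
5 | (2E,6E)-3,7-dimethyl-9-[(1S)-2,6,6-trimethylcyclohex-2-en-1-yl]nona-2,6-dien-1-yl acetate | CC(=O)OC/C=C(\C)CC/C=C(\C)CC[C@@H]1C(C)=CCCC1(C)C | intermediate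
6 | methyl oleate, methyl (9Z)-octadec-9-enoate | CCCCCCCC/C=C\CCCCCCCC(=O)OC | starting material
7 | sodium (2E,6E)-3,7-dimethyl-9-[(1S)-2,6,6-trimethylcyclohex-2-en-1-yl]nona-2,6-dien-1-olate | [Na+].[O-]C/C=C(\C)CC/C=C(\C)CC[C@@H]1C(C)=CCCC1(C)C | intermediate (not isolated)
8 | (2E,6E)-3,7-dimethyl-9-[(1S)-2,6,6-trimethylcyclohex-2-en-1-yl]nona-2,6-dien-1-yl (9Z)-octadec-9-enoate | CCCCCCCC/C=C\CCCCCCCC(=O)OC/C=C(\C)CC/C=C(\C)CC[C@@H]1C(C)=CCCC1(C)C | target

## Step count and risks
Total steps: 3. Longest linear sequence: 3.

**Risk 1, step 2 (the new step).**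

Failure modes:
- The cascade runs on to bicyclic labdane-type acetates.
- Proton loss gives the γ (exocyclic) or β (achiral) olefin.
- The allylic acetate ionises.
- Turnover in the non-polar medium is slow.
- The enantiomeric ratio is low.

The fallback uses known chemistry only and changes the disconnection to a C10 + C10 sulfone coupling. Of the numbered compounds it uses only acetic anhydride 2, from which it sets out, and it comes back at 5.

Common precursor: commercial geraniol is acetylated with 2 (Et3N, DMAP) to geranyl acetate F1.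

Left half, from one portion of F1:
- Shi epoxidation at the electron-rich 6,7-alkene uses the enantiomer of the fructose-derived ketone (made from L-sorbose) with KHSO5 and K2CO3 in MeCN/dimethoxymethane/buffer at 0 °C. It gives (6S)-6,7-epoxygeranyl acetate F2.
- ZrCl4 in CH2Cl2 opens the epoxide and closes the ring through a chair, relaying the epoxide configuration to the ring carbon. The product is the cis-hydroxy acetate [(1R,5S)-5-hydroxy-2,6,6-trimethylcyclohex-2-en-1-yl]methyl acetate F3.
- Barton–McCombie deoxygenation proceeds by way of the imidazolylthiocarbonyl derivative F4 (1,1′-thiocarbonyldiimidazole, DMAP). Bu3SnH and AIBN in toluene at 110 °C then give (S)-α-cyclogeranyl acetate F5.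
- K2CO3/MeOH gives (S)-α-cyclogeraniol F6.
- PhSSPh/Bu3P gives (S)-α-cyclogeranyl phenyl sulfide F7.
- H2O2 with catalytic (NH4)6Mo7O24 in EtOH gives (S)-α-cyclogeranyl phenyl sulfone F8.

Right half, from the other portion of F1:
- Oxidation at the E-methyl group (SeO2 cat., t-BuOOH, CH2Cl2) gives (2E,6E)-8-hydroxygeranyl acetate F9.
- CBr4/PPh3 in CH2Cl2 at 0 °C gives (2E,6E)-8-bromogeranyl acetate F10.

Union:
- F8 is lithiated (n-BuLi, THF/DMPU, −78 °C) and alkylated with F10 to the C20 sulfonyl acetate F11, obtained as both epimers at the sulfonyl-bearing carbon.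
- Na/Hg with Na2HPO4 in MeOH/THF at −20 °C removes the sulfonyl group and delivers 5.

**Risk 2, step 3.**

Failure modes are incomplete exchange on small scale, tedious separation from excess 6, and Claisen-type side reactions of the esters.

The fallback sets out from 5 and comes back at 8. Instead of a direct interchange, the alcohol is isolated and then acylated by carboxyl activation. K2CO3/MeOH at rt gives (S)-α-cyclogeranylgeraniol F12. Steglich esterification of F12 with commercial oleic acid (EDC·HCl, DMAP, CH2Cl2, 0 °C to rt) gives 8.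

**Risk 3, step 1.**

The risk is low. The concerns are traces of allylic transposition or colour bodies from the amine and anhydride system, and carry-over of isomers from commercial 1.

The fallback sets out from 1 and comes back at 3. It is a biocatalytic acyl transfer at neutral pH through a serine acyl-enzyme, using immobilised Candida antarctica lipase B and vinyl acetate in methyl tert-butyl ether at 30 °C. No new compound is made on the way.

## Further compounds
F0 | step 1 | none | none
F1 | step 2 | geranyl acetate, (2E)-3,7-dimethylocta-2,6-dien-1-yl acetate | CC(=O)OC/C=C(\C)CCC=C(C)C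
F2 | step 2 | (6S)-6,7-epoxygeranyl acetate, (2E)-5-[(2S)-3,3-dimethyloxiran-2-yl]-3-methylpent-2-en-1-yl acetate | CC(=O)OC/C=C(\C)CC[C@@H]1OC1(C)C
F3 | step 2 | [(1R,5S)-5-hydroxy-2,6,6-trimethylcyclohex-2-en-1-yl]methyl acetate | CC(=O)OC[C@@H]1C(C)=CC[C@H](O)C1(C)C
F4 | step 2 | [(1R,5S)-5-(imidazole-1-carbothioyloxy)-2,6,6-trimethylcyclohex-2-en-1-yl]methyl acetate | CC(=O)OC[C@@H]1C(C)=CC[C@H](OC(=S)n2ccnc2)C1(C)C
F5 | step 2 | (S)-α-cyclogeranyl acetate, [(1S)-2,6,6-trimethylcyclohex-2-en-1-yl]methyl acetate | CC(=O)OC[C@@H]1C(C)=CCCC1(C)C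
F6 | step 2 | (S)-α-cyclogeraniol, [(1S)-2,6,6-trimethylcyclohex-2-en-1-yl]methanol | OC[C@@H]1C(C)=CCCC1(C)C
F7 | step 2 | (S)-α-cyclogeranyl phenyl sulfide | c1ccccc1SC[C@@H]2C(C)=CCCC2(C)C
F8 | step 2 | (S)-α-cyclogeranyl phenyl sulfone | O=S(=O)(c1ccccc1)C[C@@H]2C(C)=CCCC2(C)C
F9 | step 2 | (2E,6E)-8-hydroxy-3,7-dimethylocta-2,6-dien-1-yl acetate | CC(=O)OC/C=C(\C)CC/C=C(\C)CO
F10 | step 2 | (2E,6E)-8-bromo-3,7-dimethylocta-2,6-dien-1-yl acetate | CC(=O)OC/C=C(\C)CC/C=C(\C)CBr
F11 | step 2 | (2E,6E)-3,7-dimethyl-9-(phenylsulfonyl)-9-[(1S)-2,6,6-trimethylcyclohex-2-en-1-yl]nona-2,6-dien-1-yl acetate, both C9 epimers | CC(=O)OC/C=C(\C)CC/C=C(\C)CC([C@@H]1C(C)=CCCC1(C)C)S(=O)(=O)c2ccccc2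
F12 | step 3 | (S)-α-cyclogeranylgeraniol, (2E,6E)-3,7-dimethyl-9-[(1S)-2,6,6-trimethylcyclohex-2-en-1-yl]nona-2,6-dien-1-ol | OC/C=C(\C)CC/C=C(\C)CC[C@@H]1C(C)=CCCC1(C)C
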